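**Plan**

- Retrosynthesis: the acetate is taken off first; the O8–C15 bond of the oxocane is then cut at the lactone level (C15=O); next C13–C14 (Wolff 1,2-shift, C14 from diazomethane), C13–C16 (formaldehyde) and C12=C13 (Wittig), which leads back to (+)-sclareolide.
- Forward: sclareolide supplies rings A and B and the 8α C–O bond; its lactol is extended by two carbons, hydroxymethylated at C13 and converted into an α-diazoketone. Photolysis gives a ketene at C15, which the free tertiary 8α-hydroxyl captures to close the eight-membered ring (O8, C8, C9, C11, C12, C13, C14, C15) as a lactone.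
- The lactone carbonyl is then reduced to CH2 through the α-acetoxy ether, and the silyl ether at C16 is exchanged for the acetate.
- Enabling feature: on the rigid trans-decalin the 8α-hydroxyl is equatorial and gauche to the equatorial C9 side chain, so O8 lies beside the chain that carries the ketene carbon C15. A ketene acylates a hindered tertiary hydroxyl without activation, and no other nucleophile is left in the molecule.
- Stereochemistry: C5, C8, C9 and C10 come from sclareolide; C13 is set by catalyst-controlled enamine hydroxymethylation and passes through the 1,2-shift with retention.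

Key step: step 8

Remark: labdane numbering is used (C8 = ether carbon of ring B, C13 = side-chain stereocentre, C15 = OCH2, C16 = CH2OAc); "Dec" stands for the (1R,2R,4aS,8aS)-2-hydroxy-2,5,5,8a-tetramethyldecahydronaphthalen-1-yl group; ethereal diazomethane is assumed to be prepared from commercial N-methyl-N-nitroso-p-toluenesulfonamide.

**Route**

Step 1
Reactants: 1 (+)-sclareolide
Product: 2 sclareolide lactol (3aR,5aS,9aS,9bR)-3a,6,6,9a-tetramethyldodecahydronaphtho[2,1-b]furan-2-ol as a mixture of C12 anomers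
Conditions: iBu2AlH (1.2 equiv), CH2Cl2, −78 °C; Rochelle salt work-up
Reagents that add atoms: none
Why: Half-reduction of a γ-lactone with iBu2AlH stops at the aluminium hemiacetal at low temperature and should give the lactol; the new hemiacetal centre at C12 does not matter because the ring is opened in the next step.

Step 2
Reactants: 2 sclareolide lactol; 3 N-methoxy-N-methyl-2-(triphenylphosphoranylidene)acetamide
Product: 4 (2E)-4-Dec-N-methoxy-N-methylbut-2-enamide
Conditions: PhMe, 90 °C
Reagents that add atoms: none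
Why: Wittig olefination of the lactol through its open hydroxy aldehyde with an amide-stabilised ylide should give the E-enamide under neutral conditions that leave the tertiary 8-hydroxyl unreacted.

Step 3
Reactants: 4 (2E)-4-Dec-N-methoxy-N-methylbut-2-enamide
Product: 5 4-Dec-N-methoxy-N-methylbutanamide
Conditions: H2 (1 atm), Pd/C, EtOAc, rt
Reagents that add atoms: none
Why: Heterogeneous hydrogenation saturates the conjugated C12=C13 bond and so removes the Michael acceptor next to the free hydroxyl; no stereocentre is formed.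

Step 4
Reactants: 5 4-Dec-N-methoxy-N-methylbutanamide
Product: 6 4-Dec-butanal
Conditions: iBu2AlH (2.2 equiv), THF, −78 °C; Rochelle salt work-up
Reagents that add atoms: none
Why: Reduction of an N-methoxy-N-methylamide stops at the chelated tetrahedral aluminium adduct and releases the aldehyde only on work-up, the first equivalent of hydride being spent on the hydroxyl.

Step 5
Reactants: 6 4-Dec-butanal
Product: 8 (2S)-2-(hydroxymethyl)-4-Dec-butanoic acid, via beta-hydroxy aldehyde 7 (not isolated)
Conditions: HCHO (37% aq., 3 equiv), (R)-2-[diphenyl(trimethylsilyloxy)methyl]pyrrolidine (20 mol %), pH 7 phosphate buffer, PhMe, rt; then NaClO2, NaH2PO4, 2-methylbut-2-ene, tBuOH/H2O, 0 °C to rt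
Reagents that add atoms: formaldehyde C=O; sodium chlorite [Na+].[O-]Cl=O
Why: Organocatalytic enamine α-hydroxymethylation of a linear aldehyde: formaldehyde attacks the E-enamine on the face away from the CPh2OSiMe3 group, which with the (R)-catalyst should give (S)-C13 independently of the remote decalin, and immediate Pinnick oxidation fixes the labile β-hydroxy aldehyde as the acid.

Step 6
Reactants: 8 (2S)-2-(hydroxymethyl)-4-Dec-butanoic acid
Product: 10 (2S)-2-[(tert-butyldiphenylsilyloxy)methyl]-4-Dec-butanoic acid, via bis-silylated silyl ester 9 (not isolated)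
Conditions: TBDPSCl (2.5 equiv), imidazole, DMF, rt; then K2CO3, THF/MeOH/H2O, rt
Reagents that add atoms: tert-butyl(chloro)diphenylsilane CC(C)(C)[Si](Cl)(c1ccccc1)c1ccccc1
Why: Silylation with the bulky chlorosilane takes the primary hydroxyl and the carboxyl group but not the tertiary 8-hydroxyl, and mild carbonate hydrolysis cleaves the silyl ester while the silyl ether stays.

Step 7
Reactants: 10 (2S)-2-[(tert-butyldiphenylsilyloxy)methyl]-4-Dec-butanoic acid
Product: 12 (3S)-3-[(tert-butyldiphenylsilyloxy)methyl]-1-diazo-5-Dec-pentan-2-one, via mixed isobutyl carbonic anhydride 11 (not isolated)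
Conditions: iBuOCOCl, N-methylmorpholine, THF, −15 °C; then CH2N2, Et2O, 0 °C to rt
Reagents that add atoms: diazomethane C=[N+]=[N-]; isobutyl chloroformate CC(C)COC(Cl)=O (atoms only in intermediate 11)
Why: First half of an Arndt–Eistert sequence: the mixed carbonic anhydride acylates diazomethane at the acyl carbonyl at low temperature without touching the tertiary hydroxyl or the α-stereocentre.

Step 8
Reactants: 12 (3S)-3-[(tert-butyldiphenylsilyloxy)methyl]-1-diazo-5-Dec-pentan-2-one
Product: 14 eight-membered lactone (13R)-16-(tert-butyldiphenylsilyloxy)-8α,15-epoxylabdan-15-one, via ketene 13 (not isolated)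
Conditions: hν (365 nm LED), PhMe (0.002 M), 4 Å MS, 60 °C
Reagents that add atoms: none
Why: Irradiation expels N2 and C13 migrates to the diazo carbon in the Wolff 1,2-shift (new C13–C14 bond), giving the aldoketene 13; the tertiary 8α-hydroxyl then adds to the ketene carbon C15 with proton transfer to C14, which forms the O8–C15 bond and the lactone. The closest known reaction type is the Arndt–Eistert homologation with capture of the ketene by a hindered alcohol (tert-butyl ester formation) in its intramolecular, lactone-forming version. The one ring closed is the eight-membered oxocan-2-one (O8, C8, C9, C11, C12, C13, C14, C15), formed by nucleophilic addition to the sp carbon with the C15=O bond outside the ring, formally 8-exo-dig. No new stereocentre is created: C13 keeps its configuration through the suprafacial shift and C15 is trigonal. The step needs rearrangement over direct carbene insertion and ring closure over dimerisation or hydration of the ketene; the first is favoured by photolysis of the diazoketone, the second by high dilution and slow generation of the ketene, by the absence of any other nucleophile (O16 is silylated), and by the trans-decalin, which holds O8 equatorial and gauche to the C9 chain that carries the ketene.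

Step 9
Reactants: 14 eight-membered lactone
Product: 16 (13R)-15-acetoxy-16-(tert-butyldiphenylsilyloxy)-8α,15-epoxylabdane as a mixture of C15 epimers, via aluminium hemiacetal 15 (not isolated)
Conditions: iBu2AlH (1.2 equiv), CH2Cl2, −78 °C; then pyridine, DMAP, Ac2O, −78 °C to 0 °C
Reagents that add atoms: acetic anhydride CC(=O)OC(C)=O; diisobutylaluminium hydride CC(C)C[AlH]CC(C)C (atoms only in intermediate 15)
Why: Reductive acetylation of a lactone: the aluminium hemiacetal formed at −78 °C is acetylated in situ to the cyclic α-acetoxy ether before it can open to the hydroxy aldehyde, and the new acetal centre C15 is removed in the next step.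

Step 10
Reactants: 16 α-acetoxy ether
Product: 17 (13R)-16-(tert-butyldiphenylsilyloxy)-8α,15-epoxylabdane
Conditions: Et3SiH, BF3·OEt2, CH2Cl2, −78 °C
Reagents that add atoms: none
Why: Ionic hydrogenation of an α-acetoxy ether: the Lewis acid ionises the acetate to the cyclic oxocarbenium ion, which triethylsilane reduces to the CH2–O ether, and the low temperature should spare the tertiary C8–O bond and the silyl ether.

Step 11
Reactants: 17 (13R)-16-(tert-butyldiphenylsilyloxy)-8α,15-epoxylabdane
Product: 19 target (13R)-8α,15-epoxylabdan-16-yl acetate, via primary alcohol 18 (not isolated)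
Conditions: Bu4NF, THF, rt; then Ac2O, DMAP (cat.), rt
Reagents that add atoms: acetic anhydride CC(=O)OC(C)=O
Why: Fluoride cleaves the primary silyl ether and the liberated C16 oxygen is acetylated in the same flask, leaving the cyclic ether and all stereocentres untouched.

**Compound list**

1 | (+)-sclareolide, (3aR,5aS,9aS,9bR)-3a,6,6,9a-tetramethyldecahydronaphtho[2,1-b]furan-2(1H)-one | O=C1O[C@]2(C)CC[C@H]3C(C)(C)CCC[C@]3(C)[C@H]2C1 | starting material
2 | sclareolide lactol, (3aR,5aS,9aS,9bR)-3a,6,6,9a-tetramethyldodecahydronaphtho[2,1-b]furan-2-ol (C12 anomers) | OC1O[C@]2(C)CC[C@H]3C(C)(C)CCC[C@]3(C)[C@H]2C1 | intermediate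
3 | N-methoxy-N-methyl-2-(triphenylphosphoranylidene)acetamide | CON(C)C(=O)C=P(c1ccccc1)(c1ccccc1)c1ccccc1 | starting material
4 | (2E)-4-[(1R,2R,4aS,8aS)-2-hydroxy-2,5,5,8a-tetramethyldecahydronaphthalen-1-yl]-N-methoxy-N-methylbut-2-enamide | O[C@]1(C)CC[C@H]2C(C)(C)CCC[C@]2(C)[C@H]1C/C=C/C(=O)N(C)OC | intermediate
5 | 4-[(1R,2R,4aS,8aS)-2-hydroxy-2,5,5,8a-tetramethyldecahydronaphthalen-1-yl]-N-methoxy-N-methylbutanamide | O[C@]1(C)CC[C@H]2C(C)(C)CCC[C@]2(C)[C@H]1CCCC(=O)N(C)OC | intermediate
6 | 4-[(1R,2R,4aS,8aS)-2-hydroxy-2,5,5,8a-tetramethyldecahydronaphthalen-1-yl]butanal | O[C@]1(C)CC[C@H]2C(C)(C)CCC[C@]2(C)[C@H]1CCCC=O | intermediate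
7 | (2S)-2-(hydroxymethyl)-4-[(1R,2R,4aS,8aS)-2-hydroxy-2,5,5,8a-tetramethyldecahydronaphthalen-1-yl]butanal (not isolated) | O[C@]1(C)CC[C@H]2C(C)(C)CCC[C@]2(C)[C@H]1CC[C@@H](CO)C=O | intermediate
8 | (2S)-2-(hydroxymethyl)-4-[(1R,2R,4aS,8aS)-2-hydroxy-2,5,5,8a-tetramethyldecahydronaphthalen-1-yl]butanoic acid | O[C@]1(C)CC[C@H]2C(C)(C)CCC[C@]2(C)[C@H]1CC[C@@H](CO)C(=O)O | intermediate
9 | tert-butyldiphenylsilyl (2S)-2-[(tert-butyldiphenylsilyloxy)methyl]-4-[(1R,2R,4aS,8aS)-2-hydroxy-2,5,5,8a-tetramethyldecahydronaphthalen-1-yl]butanoate (not isolated) | O[C@]1(C)CC[C@H]2C(C)(C)CCC[C@]2(C)[C@H]1CC[C@@H](CO[Si](c1ccccc1)(c1ccccc1)C(C)(C)C)C(=O)O[Si](c1ccccc1)(c1ccccc1)C(C)(C)C | intermediate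
10 | (2S)-2-[(tert-butyldiphenylsilyloxy)methyl]-4-[(1R,2R,4aS,8aS)-2-hydroxy-2,5,5,8a-tetramethyldecahydronaphthalen-1-yl]butanoic acid | O[C@]1(C)CC[C@H]2C(C)(C)CCC[C@]2(C)[C@H]1CC[C@@H](CO[Si](c1ccccc1)(c1ccccc1)C(C)(C)C)C(=O)O | intermediate
11 | mixed anhydride of acid 10 with isobutyl hydrogen carbonate (not isolated) | O[C@]1(C)CC[C@H]2C(C)(C)CCC[C@]2(C)[C@H]1CC[C@@H](CO[Si](c1ccccc1)(c1ccccc1)C(C)(C)C)C(=O)OC(=O)OCC(C)C | intermediate
12 | (3S)-3-[(tert-butyldiphenylsilyloxy)methyl]-1-diazo-5-[(1R,2R,4aS,8aS)-2-hydroxy-2,5,5,8a-tetramethyldecahydronaphthalen-1-yl]pentan-2-one | O[C@]1(C)CC[C@H]2C(C)(C)CCC[C@]2(C)[C@H]1CC[C@@H](CO[Si](c1ccccc1)(c1ccccc1)C(C)(C)C)C(=O)C=[N+]=[N-] | intermediate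
13 | ketene (3R)-3-[(tert-butyldiphenylsilyloxy)methyl]-5-[(1R,2R,4aS,8aS)-2-hydroxy-2,5,5,8a-tetramethyldecahydronaphthalen-1-yl]pent-1-en-1-one (not isolated) | O[C@]1(C)CC[C@H]2C(C)(C)CCC[C@]2(C)[C@H]1CC[C@@H](CO[Si](c1ccccc1)(c1ccccc1)C(C)(C)C)C=C=O | intermediate
14 | (13R)-16-(tert-butyldiphenylsilyloxy)-8α,15-epoxylabdan-15-one (oxocan-2-one trans-fused to ring B) | CC(C)(C)[Si](c1ccccc1)(c1ccccc1)OC[C@H]1CC(=O)O[C@]2(C)CC[C@H]3C(C)(C)CCC[C@]3(C)[C@H]2CC1 | intermediate
15 | diisobutylaluminium hemiacetal of lactone 14 (not isolated, C15 epimers) | CC(C)(C)[Si](c1ccccc1)(c1ccccc1)OC[C@H]1CC(O[Al](CC(C)C)CC(C)C)O[C@]2(C)CC[C@H]3C(C)(C)CCC[C@]3(C)[C@H]2CC1 | intermediate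
16 | (13R)-15-acetoxy-16-(tert-butyldiphenylsilyloxy)-8α,15-epoxylabdane (C15 epimers) | CC(C)(C)[Si](c1ccccc1)(c1ccccc1)OC[C@H]1CC(OC(C)=O)O[C@]2(C)CC[C@H]3C(C)(C)CCC[C@]3(C)[C@H]2CC1 | intermediate
17 | (13R)-16-(tert-butyldiphenylsilyloxy)-8α,15-epoxylabdane | CC(C)(C)[Si](c1ccccc1)(c1ccccc1)OC[C@H]1CCO[C@]2(C)CC[C@H]3C(C)(C)CCC[C@]3(C)[C@H]2CC1 | intermediate
18 | (13R)-8α,15-epoxylabdan-16-ol (not isolated) | OC[C@H]1CCO[C@]2(C)CC[C@H]3C(C)(C)CCC[C@]3(C)[C@H]2CC1 | intermediate
19 | (13R)-8α,15-epoxylabdan-16-yl acetate (CNP0152986.1) | CC(=O)OC[C@H]1CCO[C@]2(C)CC[C@H]3C(C)(C)CCC[C@]3(C)[C@H]2CC1 | target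

**Count and risks**

Total step count: 11. Longest linear sequence: 11 steps (from 1 to 19).

Steps most likely to fail:

1. Step 8 (ketene ring closure). The ketene may be consumed by dimerisation or by traces of water faster than the hindered tertiary hydroxyl closes the eight-membered ring, or direct carbene insertion may compete with the 1,2-shift. The fallback sets out from diazoketone 12 and closes the same ring through the same O8–C15 bond by carbenoid O–H insertion. Rh2(OAc)4 (1 mol %) in benzene at high dilution and 80 °C should give the oxocan-3-one (13S)-16-(tert-butyldiphenylsilyloxy)-8α,15-epoxylabdan-14-one F1. NaBH4 in MeOH at −20 °C reduces the ketone to the 14-alcohol F2; NaH, CS2 and MeI convert it into the S-methyl xanthate F3; and Bu3SnH/AIBN in toluene at 110 °C removes the oxygen (Barton–McCombie deoxygenation). The fallback comes back to the route at compound 17.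

2. Step 5 (enamine hydroxymethylation). Facial control by the catalyst may be insufficient on this substrate, or the β-hydroxy aldehyde may lose water or undergo retro-aldol cleavage before it is oxidised. The fallback replaces catalyst control by an oxazolidinone auxiliary and sets out from aldehyde 6. Pinnick oxidation gives the acid 4-Dec-butanoic acid F4. PivCl, Et3N, LiCl and (R)-4-benzyl-1,3-oxazolidin-2-one give the N-acyl oxazolidinone F5. N-(trimethylsilyl)imidazole caps the tertiary hydroxyl as the trimethylsilyl ether F6. TiCl4/iPr2NEt followed by s-trioxane/TiCl4 should hydroxymethylate the Z-titanium enolate on the face away from the benzyl group to give the (S)-hydroxymethyl imide F7. LiOH/H2O2 cleavage with mildly acidic work-up (loss of the trimethylsilyl group) comes back to the route at compound 8.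

3. Step 10 (oxocarbenium reduction). The tert-alkyl oxocarbenium ion may fragment by ionisation of the C8–O bond before hydride is delivered, which would open the ring and lead to elimination in ring B. The fallback avoids the cation and sets out from lactone 14. Lawesson's reagent in toluene at 100 °C should give the thionolactone F8, and Raney Ni in EtOH at rt desulfurises the C=S group to CH2. The fallback comes back to the route at compound 17.

Further compounds
F1 | step 8 | (13S)-16-(tert-butyldiphenylsilyloxy)-8α,15-epoxylabdan-14-one | CC(C)(C)[Si](c1ccccc1)(c1ccccc1)OC[C@H]1C(=O)CO[C@]2(C)CC[C@H]3C(C)(C)CCC[C@]3(C)[C@H]2CC1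
F2 | step 8 | 16-(tert-butyldiphenylsilyloxy)-8α,15-epoxylabdan-14-ol (C14 epimers) | CC(C)(C)[Si](c1ccccc1)(c1ccccc1)OC[C@H]1C(O)CO[C@]2(C)CC[C@H]3C(C)(C)CCC[C@]3(C)[C@H]2CC1
F3 | step 8 | O-[16-(tert-butyldiphenylsilyloxy)-8α,15-epoxylabdan-14-yl] S-methyl dithiocarbonate | CC(C)(C)[Si](c1ccccc1)(c1ccccc1)OC[C@H]1C(OC(=S)SC)CO[C@]2(C)CC[C@H]3C(C)(C)CCC[C@]3(C)[C@H]2CC1
F4 | step 5 | 4-[(1R,2R,4aS,8aS)-2-hydroxy-2,5,5,8a-tetramethyldecahydronaphthalen-1-yl]butanoic acid | O[C@]1(C)CC[C@H]2C(C)(C)CCC[C@]2(C)[C@H]1CCCC(=O)O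
F5 | step 5 | (4R)-4-benzyl-3-{4-[(1R,2R,4aS,8aS)-2-hydroxy-2,5,5,8a-tetramethyldecahydronaphthalen-1-yl]butanoyl}-1,3-oxazolidin-2-one | O[C@]1(C)CC[C@H]2C(C)(C)CCC[C@]2(C)[C@H]1CCCC(=O)N1[C@H](Cc2ccccc2)COC1=O
F6 | step 5 | (4R)-4-benzyl-3-{4-[(1R,2R,4aS,8aS)-2,5,5,8a-tetramethyl-2-(trimethylsilyloxy)decahydronaphthalen-1-yl]butanoyl}-1,3-oxazolidin-2-one | C[Si](C)(C)O[C@]1(C)CC[C@H]2C(C)(C)CCC[C@]2(C)[C@H]1CCCC(=O)N1[C@H](Cc2ccccc2)COC1=O
F7 | step 5 | (4R)-4-benzyl-3-{(2S)-2-(hydroxymethyl)-4-[(1R,2R,4aS,8aS)-2,5,5,8a-tetramethyl-2-(trimethylsilyloxy)decahydronaphthalen-1-yl]butanoyl}-1,3-oxazolidin-2-one | C[Si](C)(C)O[C@]1(C)CC[C@H]2C(C)(C)CCC[C@]2(C)[C@H]1CC[C@@H](CO)C(=O)N1[C@H](Cc2ccccc2)COC1=O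
F8 | step 10 | (13R)-16-(tert-butyldiphenylsilyloxy)-8α,15-epoxylabdane-15-thione | CC(C)(C)[Si](c1ccccc1)(c1ccccc1)OC[C@H]1CC(=S)O[C@]2(C)CC[C@H]3C(C)(C)CCC[C@]3(C)[C@H]2CC1
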